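The constants are made up, and the outcome is calculated.

I decide to put grey and ochre on one clock and to reckon in fractions of the charged substrate.

    2 substrate → self-condensation product (k1 = 3.4 × 10⁻⁵ M⁻¹ s⁻¹)
    catalyst intermediate → free catalyst + target (k2 = 0.35 s⁻¹)
    substrate + free catalyst → catalyst intermediate (k3 = 4.0 M⁻¹ s⁻¹)

- grey: substrate 0.017 M; free catalyst 24 µM; time 2.5 h
- ochre: substrate 0.017 M; free catalyst 24 µM; time 4.0 h

1. which of these there is most of at the end, counted by the substrate in it, grey (substrate / target / catalyst intermediate)
2. which of these there is most of at the end, counted by the substrate in it, ochre (substrate / target / catalyst intermediate)
3. the largest of these amounts at the end, in percent of the substrate charged, grey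
4. the largest of these amounts at the end, in percent of the substrate charged, ochre

Free catalyst takes up substrate as catalyst intermediate, which releases target and gives the free catalyst back. I set self-condensation aside at first, because in grey at the start the catalyst path uses substrate 83 times as fast as self-condensation does.

For grey I get 0.864 and for ochre 1.38 from the capture number, meaning the capture constant times the catalyst charged times the time. Held at its charge, free catalyst makes substrate fall pseudo-first-order, and the fraction left is the exponential of minus this number: 0.421 in grey and 0.251 in ochre.

One number is not enough, though: part of the catalyst sits as intermediate. The free share is one over one plus 0.194 times the fraction left, where that constant is the substrate charge times the capture constant over the release constant. Integrating takes from the capture number this constant times the fraction already consumed. So I put the first answer back: grey goes to 0.472, and once more to 0.467. The same two rounds take ochre to 0.288. Counting all the substrate consumed as target, my target fractions are 0.533 in grey and 0.712 in ochre.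

The forecast names target in grey at 53 % and target in ochre at 71 %, calling the turnover “close to first order with only mild saturation”.

The flask gives target at 53.1 % in grey and target at 70.8 % in ochre. At 1.25 h, grey holds 88.2 % of its catalyst charge free. The neighbour flask with 9.6 × 10⁻⁵ M of free catalyst, grey otherwise, has a capture number of 3.46. One round of putting back gives me a fraction left of 0.0379, and that flask ends with 3.8 % of its substrate left.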